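**Retrosynthetic overview**

1. Numbering (macrolide): C1 lactone carbonyl, C2 CHMe, C3 and C5 the two carbonyl carbons, ring B = C6–C7–C12–C13=C14–C15, ring A = C7–C8–C9=C10(Me)–C11–C12, C16 CHMe, C17–C20 the Z,Z-diene, C21 the carbinol carbon.
2. Enabling feature: ring B is a cyclohexene whose C13=C14 bond lies between the sp3 carbons C12 and C15 and whose C6 carries the C5 carbonyl (enol) carbon. This is a Diels–Alder retron (dienophile C6=C7 activated by C5=O, diene C12=C13–C14=C15), and C7 and C12 are already joined by the four carbons of ring A with its cis C9=C10 bond.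
3. Key disconnection: C6–C15 and C7–C12 across the ring. It opens rings A and B at once and expands the 14-membered lactone to a 22-membered macrolactone, a ring that is not in the target. The enone is unveiled only inside this ring by oxidation of C5–OH, and C3 stays a silyl-protected carbinol so that C2 cannot epimerize.
4. The 22-membered ring comes from Suzuki ring closure at C13–C14 of a linear ester made from three pieces: acid C1–C5 (Evans aldol), alkyne–boronate C6–C13 (carbomagnesiation, Negishi coupling, alkynylation, hydroboration) and iodotrienol C14–C21 (Roche ester, Takai, Wittig, semi-reduction). They are joined by esterification at O–C1 and alkenylzinc addition at C5–C6.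
5. Ring order: 22-membered lactone (step 25), then rings A and B together by transannular Diels–Alder reaction (step 26), which leaves the 14-membered lactone. Ring B is completed in this last ring-forming event; only desilylation and oxidation at C3 follow.

Key step: step 26

Assumption: the enol drawn in the target is one tautomer of the enolized C3/C5 diketone, and the tautomers and enol geometries interconvert freely, so the diketone oxidation level is the goal, while C2 is treated as a defined centre that must not be epimerized. (TBS = tert-butyldimethylsilyl; Bpin = 4,4,5,5-tetramethyl-1,3,2-dioxaborolan-2-yl.)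

**Fragment C (C14–C21)**

Step 1
Reactants: 1 methyl (S)-3-hydroxy-2-methylpropanoate
Product: 2 methyl (S)-3-(TBS-oxy)-2-methylpropanoate
Conditions: TBSCl, imidazole, CH2Cl2, 0 °C to rt
Reagents that add atoms: tert-butyldimethylsilyl chloride, CC(C)(C)[Si](C)(C)Cl
Why: Silyl ether formation masks the primary alcohol through the olefination steps and leaves the chiral-pool stereocentre (the later C16) untouched.

Step 2
Reactants: 2 methyl (S)-3-(TBS-oxy)-2-methylpropanoate
Product: 3 (S)-3-(TBS-oxy)-2-methylpropanal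
Conditions: i-Bu2AlH (1.05 equiv), CH2Cl2, −78 °C; aq Rochelle salt
Reagents that add atoms: none
Why: Partial ester reduction stops at the aldehyde because the tetrahedral aluminium hemiacetal survives at −78 °C until work-up, and the α-stereocentre is kept by using the aldehyde at once.

Step 3
Reactants: 3 (S)-3-(TBS-oxy)-2-methylpropanal
Product: 4 tert-butyl{[(2R,3E)-4-iodo-2-methylbut-3-en-1-yl]oxy}dimethylsilane
Conditions: CrCl2 (6 equiv), CHI3 (2 equiv), THF/1,4-dioxane, 0 °C to rt
Reagents that add atoms: iodoform, IC(I)I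
Why: Takai olefination should give the (E)-alkenyl iodide (anti elimination from the gem-dichromium adduct) under non-basic conditions, so the α-stereocentre does not epimerize.

Step 4
Reactants: 4 tert-butyl{[(2R,3E)-4-iodo-2-methylbut-3-en-1-yl]oxy}dimethylsilane
Product: 5 (2R,3E)-4-iodo-2-methylbut-3-en-1-ol
Conditions: camphorsulfonic acid (cat.), MeOH, 0 °C to rt
Reagents that add atoms: none
Why: Acid-catalysed methanolysis cleaves the primary silyl ether and does not touch the alkenyl iodide.

Step 5
Reactants: 5 (2R,3E)-4-iodo-2-methylbut-3-en-1-ol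
Product: 6 (1E,3R)-1,4-diiodo-3-methylbut-1-ene
Conditions: I2, PPh3, imidazole, CH2Cl2, 0 °C, dark
Reagents that add atoms: iodine, II
Why: Appel-type iodination proceeds by SN2 displacement of the oxyphosphonium ion at the primary carbon, one carbon away from the stereocentre.

Step 6
Reactants: 6 (1E,3R)-1,4-diiodo-3-methylbut-1-ene
Product: 7 [(2R,3E)-4-iodo-2-methylbut-3-en-1-yl]triphenylphosphonium iodide
Conditions: PPh3 (3 equiv), MeCN, 80 °C, dark
Reagents that add atoms: triphenylphosphine, c1ccc(cc1)P(c1ccccc1)c1ccccc1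
Why: SN2 alkylation of the phosphine by the primary iodide gives the Wittig salt, and the sp2 C–I bond is inert to phosphine in the absence of a metal catalyst.

Step 7
Reactants: 8 (R)-but-3-yn-2-ol
Product: 9 (R)-(but-3-yn-2-yloxy)(tert-butyl)dimethylsilane
Conditions: TBSCl, imidazole, DMF, rt
Reagents that add atoms: tert-butyldimethylsilyl chloride, CC(C)(C)[Si](C)(C)Cl
Why: Silylation of the chiral-pool propargylic alcohol (the later C21) occurs at oxygen with retention of configuration.

Step 8
Reactants: 9 (R)-(but-3-yn-2-yloxy)(tert-butyl)dimethylsilane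
Product: 11 (R)-4-(TBS-oxy)pent-2-ynal, via lithium acetylide 10 (not isolated)
Conditions: n-BuLi, THF, −78 °C; DMF; reverse quench into cold aq KH2PO4
Reagents that add atoms: N,N-dimethylformamide, CN(C)C=O
Why: Formylation of the lithium acetylide with DMF gives the ynal, and the buffered reverse quench avoids amine addition to the ynal and loss of the propargylic stereocentre.

Step 9
Reactants: 7 [(2R,3E)-4-iodo-2-methylbut-3-en-1-yl]triphenylphosphonium iodide; 11 (R)-4-(TBS-oxy)pent-2-ynal
Product: 13 tert-butyl{[(2R,5Z,7S,8E)-9-iodo-7-methylnona-5,8-dien-3-yn-2-yl]oxy}dimethylsilane, via phosphorus ylide 12 (not isolated)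
Conditions: NaHMDS, THF, −78 °C; then 11, −78 to 0 °C
Reagents that add atoms: none
Why: Wittig reaction of the non-stabilized ylide under lithium-free conditions should give the (Z)-enyne through the kinetic cis-oxaphosphetane, with both stereocentres remote from the reacting carbons and the (E)-alkenyl iodide stable to the cold amide base.

Step 10
Reactants: 13 tert-butyl{[(2R,5Z,7S,8E)-9-iodo-7-methylnona-5,8-dien-3-yn-2-yl]oxy}dimethylsilane
Product: 14 tert-butyl{[(2R,3Z,5Z,7S,8E)-9-iodo-7-methylnona-3,5,8-trien-2-yl]oxy}dimethylsilane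
Conditions: Zn(Cu/Ag) [Zn dust, Cu(OAc)2, AgNO3], MeOH/H2O (1:1), rt, dark
Reagents that add atoms: none
Why: The zinc(copper/silver) semi-reduction adds two hydrogens syn to the conjugated alkyne only, which should give the Z,Z-diene without over-reduction and without touching the alkenyl iodide.

Step 11
Reactants: 14 tert-butyl{[(2R,3Z,5Z,7S,8E)-9-iodo-7-methylnona-3,5,8-trien-2-yl]oxy}dimethylsilane
Product: 15 (2R,3Z,5Z,7S,8E)-9-iodo-7-methylnona-3,5,8-trien-2-ol
Conditions: Bu4NF, THF, 0 °C to rt
Reagents that add atoms: none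
Why: Fluoride-mediated desilylation frees the secondary alcohol needed for the ester bond without affecting any stereocentre or double bond.

**Fragment A (C1–C5)**

Step 12
Reactants: 16 (S)-4-benzyl-3-propanoyl-1,3-oxazolidin-2-one; 17 3-(TBS-oxy)propanal
Product: 19 (S)-4-benzyl-3-[(2S,3R)-5-(TBS-oxy)-3-hydroxy-2-methylpentanoyl]-1,3-oxazolidin-2-one, via boron enolate 18 (not isolated)
Conditions: Bu2BOTf, Et3N, CH2Cl2, 0 °C; 17, −78 to 0 °C; then pH 7 buffer, MeOH, H2O2
Reagents that add atoms: none
Why: Evans syn aldol reaction, in which the (Z)-boron enolate adds through a chair transition state on the face away from the benzyl group, sets C2 as S (and C3 as R, a centre that is later oxidized).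

Step 13
Reactants: 19 (S)-4-benzyl-3-[(2S,3R)-5-(TBS-oxy)-3-hydroxy-2-methylpentanoyl]-1,3-oxazolidin-2-one
Product: 20 (S)-4-benzyl-3-[(2S,3R)-3,5-bis(TBS-oxy)-2-methylpentanoyl]-1,3-oxazolidin-2-one
Conditions: TBSOTf, 2,6-lutidine, CH2Cl2, −78 to 0 °C
Reagents that add atoms: tert-butyldimethylsilyl triflate, CC(C)(C)[Si](C)(C)OS(=O)(=O)C(F)(F)F
Why: Silylation of the β-hydroxy group with the silyl triflate and a hindered base prevents retro-aldol cleavage and keeps C3 as a protected carbinol until after the cycloaddition.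

Step 14
Reactants: 20 (S)-4-benzyl-3-[(2S,3R)-3,5-bis(TBS-oxy)-2-methylpentanoyl]-1,3-oxazolidin-2-one
Product: 21 (2S,3R)-3,5-bis(TBS-oxy)-2-methylpentanoic acid
Conditions: LiOH, H2O2, THF/H2O, 0 °C; aq Na2SO3; aq NaHSO4 to pH 4
Reagents that add atoms: hydrogen peroxide, OO
Why: Lithium hydroperoxide attacks the exocyclic imide carbonyl selectively and frees the acid without epimerizing C2.

**Fragment B (C6–C13)**

Step 15
Reactants: 22 prop-2-yn-1-ol
Product: 24 (Z)-3-iodo-2-methylprop-2-en-1-ol, via alkenylmagnesium alkoxide 23 (not isolated)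
Conditions: MeMgBr (2.5 equiv), CuI (10 mol %), THF, −10 °C to rt; then I2, −78 to 0 °C
Reagents that add atoms: methylmagnesium bromide, C[Mg]Br; iodine, II
Why: Copper-catalysed anti carbomagnesiation of the propargylic alkoxide (the alkoxide chelate holds magnesium cis to the CH2O group) followed by iodinolysis with retention gives the Z-trisubstituted alkenyl iodide that becomes the cis C9=C10 bond of ring A.

Step 16
Reactants: 24 (Z)-3-iodo-2-methylprop-2-en-1-ol; 25 (3-bromoprop-1-yn-1-yl)trimethylsilane
Product: 27 (Z)-2-methyl-6-(trimethylsilyl)hex-2-en-5-yn-1-ol, via propargylzinc bromide 26 (not isolated)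
Conditions: 25, Zn dust, THF, 0 °C (2.5 equiv of 26); then 24, Pd(PPh3)4 (5 mol %), THF, rt
Reagents that add atoms: none
Why: Negishi coupling of the silyl-capped propargylzinc at its sp3 carbon, with retention of the alkene geometry, should give the skipped (1,4-) enyne, the silyl cap suppressing the allenyl isomer and one equivalent of the zinc reagent serving to deprotonate the hydroxyl group.

Step 17
Reactants: 27 (Z)-2-methyl-6-(trimethylsilyl)hex-2-en-5-yn-1-ol
Product: 28 [(Z)-6-bromo-5-methylhex-4-en-1-yn-1-yl]trimethylsilane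
Conditions: CBr4, PPh3, CH2Cl2, −20 to 0 °C
Reagents that add atoms: tetrabromomethane, BrC(Br)(Br)Br
Why: Appel bromination of the primary allylic alcohol at low temperature gives the allylic bromide without allylic transposition or loss of the Z geometry.

Step 18
Reactants: 28 [(Z)-6-bromo-5-methylhex-4-en-1-yn-1-yl]trimethylsilane
Product: 29 trimethyl[(Z)-5-methyloct-4-ene-1,7-diyn-1-yl]silane
Conditions: HC≡CMgBr (3 equiv), CuBr·SMe2 (10 mol %), THF, 0 °C to rt
Reagents that add atoms: ethynylmagnesium bromide, C#C[Mg]Br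
Why: Copper-catalysed SN2 coupling of the alkynyl Grignard reagent at the primary allylic carbon gives the skipped enediyne with retention of the Z-alkene, the two alkynes being told apart by the silyl cap.

Step 19
Reactants: 29 trimethyl[(Z)-5-methyloct-4-ene-1,7-diyn-1-yl]silane
Product: 30 trimethyl[(4Z,7E)-5-methyl-8-(Bpin)octa-4,7-dien-1-yn-1-yl]silane
Conditions: pinacolborane, Cp2Zr(H)Cl (10 mol %), Et3N (10 mol %), CH2Cl2, 40 °C
Reagents that add atoms: pinacolborane, CC1(C)OBOC1(C)C
Why: Zirconium-catalysed syn hydroboration of the terminal alkyne places boron at the terminal carbon and gives the (E)-alkenylboronate, while the silyl alkyne and the trisubstituted alkene do not react.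

Step 20
Reactants: 30 trimethyl[(4Z,7E)-5-methyl-8-(Bpin)octa-4,7-dien-1-yn-1-yl]silane
Product: 31 4,4,5,5-tetramethyl-2-[(1E,4Z)-4-methylocta-1,4-dien-7-yn-1-yl]-1,3,2-dioxaborolane
Conditions: K2CO3 (0.2 equiv), MeOH, rt
Reagents that add atoms: none
Why: Mild base-catalysed methanolysis of the C–Si bond frees the second terminal alkyne, and the pinacol boronate is stable to carbonate in methanol at room temperature.

**Assembly, ring closure and endgame**

Step 21
Reactants: 21 (2S,3R)-3,5-bis(TBS-oxy)-2-methylpentanoic acid; 15 (2R,3Z,5Z,7S,8E)-9-iodo-7-methylnona-3,5,8-trien-2-ol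
Product: 33 (2R,3Z,5Z,7S,8E)-9-iodo-7-methylnona-3,5,8-trien-2-yl (2S,3R)-3,5-bis(TBS-oxy)-2-methylpentanoate, via mixed anhydride 32 (not isolated)
Conditions: 2,4,6-trichlorobenzoyl chloride, Et3N, THF, rt; then 15, DMAP, toluene, rt
Reagents that add atoms: none
Why: Yamaguchi esterification through the mixed anhydride acylates the hindered secondary allylic alcohol at oxygen, so C21 is retained and C2 is not expected to epimerize.

Step 22
Reactants: 33 iodotrienyl (2S,3R)-3,5-bis(TBS-oxy)-2-methylpentanoate
Product: 34 (2R,3Z,5Z,7S,8E)-9-iodo-7-methylnona-3,5,8-trien-2-yl (2S,3R)-3-(TBS-oxy)-5-hydroxy-2-methylpentanoate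
Conditions: HF·pyridine, pyridine, THF, 0 °C
Reagents that add atoms: none
Why: The primary silyl ether is cleaved much faster than the hindered secondary one by buffered HF·pyridine, and the alcohol is oxidized at once so that it cannot lactonize onto the ester.

Step 23
Reactants: 34 iodotrienyl (2S,3R)-3-(TBS-oxy)-5-hydroxy-2-methylpentanoate
Product: 35 (2R,3Z,5Z,7S,8E)-9-iodo-7-methylnona-3,5,8-trien-2-yl (2S,3R)-3-(TBS-oxy)-2-methyl-5-oxopentanoate
Conditions: Dess–Martin periodinane, NaHCO3, CH2Cl2, 0 °C to rt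
Reagents that add atoms: none
Why: Buffered Dess–Martin oxidation gives the β-silyloxy aldehyde under non-basic conditions, which avoids β-elimination and epimerization.

Step 24
Reactants: 31 4,4,5,5-tetramethyl-2-[(1E,4Z)-4-methylocta-1,4-dien-7-yn-1-yl]-1,3,2-dioxaborolane; 35 iodotrienyl (2S,3R)-3-(TBS-oxy)-2-methyl-5-oxopentanoate
Product: 38 (2R,3Z,5Z,7S,8E)-9-iodo-7-methylnona-3,5,8-trien-2-yl (2S,3R,6E,9Z,12E)-3-(TBS-oxy)-5-hydroxy-2,10-dimethyl-13-(Bpin)trideca-6,9,12-trienoate (both C5 epimers), via alkenylzirconocene chloride 36 (not isolated), via alkenylmethylzinc 37 (not isolated)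
Conditions: 31, Cp2Zr(H)Cl (1.05 equiv), CH2Cl2, rt; Me2Zn, −65 °C; then 35, −65 to 0 °C
Reagents that add atoms: none
Why: Syn hydrozirconation of the terminal alkyne, zirconium-to-zinc transmetalation and 1,2-addition of the (E)-alkenylzinc to the aldehyde build the C5–C6 bond and the E C6=C7 bond, while the new C5 carbinol centre is left uncontrolled because it becomes a ketone and the boronate, alkenyl iodide and ester are inert to the organozinc.

Step 25
Reactants: 38 linear iodo boronate allylic alcohol (both C5 epimers)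
Product: 39 22-membered lactone: 21-olide of (2S,3R,6E,9Z,12E,14E,17Z,19Z)-3-(TBS-oxy)-5,21-dihydroxy-2,10,16-trimethyldocosa-6,9,12,14,17,19-hexaenoic acid (C16 and C21 as in 15; both C5 epimers)
Conditions: Pd(PPh3)4 (20 mol %), TlOEt (3 equiv), THF/H2O (3:1), rt, 1 mM
Reagents that add atoms: none
Why: Intramolecular Suzuki–Miyaura coupling at high dilution closes the 22-membered ring and creates the (E,E)-diene with retention of both alkene geometries, the thallium base allowing coupling at room temperature, and no cycloaddition can occur because the dienophile is still an unactivated allylic alcohol.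

Step 26
Reactants: 39 22-membered macrocyclic dienol (both C5 epimers)
Product: 41 tricyclic keto lactone with the ring system and all ring stereocentres of the target, C5 ketone and (3R)-TBS-oxy group, via macrocyclic enone 40 (not isolated)
Conditions: Dess–Martin periodinane, NaHCO3, CH2Cl2, 0 °C to rt; then toluene, 40 °C
Reagents that add atoms: none
Why: Oxidation of the allylic alcohol unveils the (E)-enone only inside the 22-membered ring, where it lies across the ring from the (E,E)-diene, and a concerted, asynchronous transannular Diels–Alder reaction should follow (closest known reaction types: macrocyclization–transannular cycloaddition sequences of macrolactone polyenes and the near-room-temperature cyclization of 1,7,9-decatrien-3-ones). Ring B closes as the six-membered [4+2] ring through the new bonds C6–C15 and C7–C12, ring A closes at the same time as a six-membered ring in the fused mode through the four-carbon tether C8–C11, and the 22-membered ring is thereby cut down to the 14-membered lactone. C6 and C7 come out trans because the dienophile is E, C12 and C15 carry their ring substituents cis because the diene is E,E, and the trans ring fusion together with the cis relation of C5 and C16 follows from the endo transition state with the C5 carbonyl under the diene (for an E-dienophile held by two tethers the only alternative is the exo mode, which would give the cis-fused bicycle). The diene face is set by C16: with its hydrogen eclipsing C14–H (A(1,3) strain) the methyl group points away from the dienophile and the Z-alkenyl arm that leads round the ring to the dienophile lies on the attacked face, a bias that is modest for an E-alkene and is expected to be reinforced by the ring. Regioselectivity is secured by the short tether (the other pairing would give a bridged ring), the Z,Z-diene cannot compete because it cannot reach an s-cis geometry, and premature cycloaddition is excluded because diene and activated dienophile never coexist before this step.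

Step 27
Reactants: 41 tricyclic keto lactone with (3R)-TBS-oxy group
Product: 42 tricyclic (3R)-3-hydroxy-5-keto lactone (the target with C3 at the carbinol level)
Conditions: HF·pyridine, THF, 0 °C to rt
Reagents that add atoms: none
Why: Acidic fluoride removes the last silyl ether to give the β-hydroxy ketone without base, so neither retro-aldol cleavage nor epimerization at C2 or C6 is expected.

Step 28
Reactants: 42 tricyclic (3R)-3-hydroxy-5-keto lactone
Product: 43 CNP0360406.1
Conditions: Dess–Martin periodinane (1.5 equiv), NaHCO3, CH2Cl2, 0 °C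
Reagents that add atoms: none
Why: Dess–Martin oxidation of the β-hydroxy ketone gives the 1,3-diketone, which enolizes to the target, and because C2 was flanked by an sp3 carbinol until this buffered, non-basic last step its S configuration should be retained.

**Compound list**

1 | methyl (S)-3-hydroxy-2-methylpropanoate | OC[C@H](C)C(=O)OC | starting material
2 | methyl (S)-3-(TBS-oxy)-2-methylpropanoate | CC(C)(C)[Si](C)(C)OC[C@H](C)C(=O)OC | intermediate
3 | (S)-3-(TBS-oxy)-2-methylpropanal | CC(C)(C)[Si](C)(C)OC[C@H](C)C=O | intermediate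
4 | tert-butyl{[(2R,3E)-4-iodo-2-methylbut-3-en-1-yl]oxy}dimethylsilane | CC(C)(C)[Si](C)(C)OC[C@H](C)/C=C/I | intermediate
5 | (2R,3E)-4-iodo-2-methylbut-3-en-1-ol | OC[C@H](C)/C=C/I | intermediate
6 | (1E,3R)-1,4-diiodo-3-methylbut-1-ene | IC[C@H](C)/C=C/I | intermediate
7 | [(2R,3E)-4-iodo-2-methylbut-3-en-1-yl]triphenylphosphonium iodide | [I-].c1ccccc1[P+](c1ccccc1)(c1ccccc1)C[C@H](C)/C=C/I | intermediate
8 | (R)-but-3-yn-2-ol | O[C@H](C)C#C | starting material
9 | (R)-(but-3-yn-2-yloxy)(tert-butyl)dimethylsilane | CC(C)(C)[Si](C)(C)O[C@H](C)C#C | intermediate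
10 | lithium acetylide of 9 | CC(C)(C)[Si](C)(C)O[C@H](C)C#C[Li] | intermediate (not isolated)
11 | (R)-4-(TBS-oxy)pent-2-ynal | CC(C)(C)[Si](C)(C)O[C@H](C)C#CC=O | intermediate
12 | phosphorus ylide from 7 | c1ccccc1P(c1ccccc1)(c1ccccc1)=C[C@H](C)/C=C/I | intermediate (not isolated)
13 | tert-butyl{[(2R,5Z,7S,8E)-9-iodo-7-methylnona-5,8-dien-3-yn-2-yl]oxy}dimethylsilane | CC(C)(C)[Si](C)(C)O[C@H](C)C#C/C=C\[C@H](C)/C=C/I | intermediate
14 | tert-butyl{[(2R,3Z,5Z,7S,8E)-9-iodo-7-methylnona-3,5,8-trien-2-yl]oxy}dimethylsilane | CC(C)(C)[Si](C)(C)O[C@H](C)/C=C\C=C/[C@H](C)/C=C/I | intermediate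
15 | (2R,3Z,5Z,7S,8E)-9-iodo-7-methylnona-3,5,8-trien-2-ol (fragment C) | O[C@H](C)/C=C\C=C/[C@H](C)/C=C/I | intermediate
16 | (S)-4-benzyl-3-propanoyl-1,3-oxazolidin-2-one | CCC(=O)N1[C@@H](Cc2ccccc2)COC1=O | starting material
17 | 3-(TBS-oxy)propanal | CC(C)(C)[Si](C)(C)OCCC=O | starting material
18 | (Z)-dibutylboron enolate of 16 | C/C=C(\OB(CCCC)CCCC)N1[C@@H](Cc2ccccc2)COC1=O | intermediate (not isolated)
19 | (S)-4-benzyl-3-[(2S,3R)-5-(TBS-oxy)-3-hydroxy-2-methylpentanoyl]-1,3-oxazolidin-2-one | CC(C)(C)[Si](C)(C)OCC[C@@H](O)[C@H](C)C(=O)N1[C@@H](Cc2ccccc2)COC1=O | intermediate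
20 | (S)-4-benzyl-3-[(2S,3R)-3,5-bis(TBS-oxy)-2-methylpentanoyl]-1,3-oxazolidin-2-one | CC(C)(C)[Si](C)(C)OCC[C@@H](O[Si](C)(C)C(C)(C)C)[C@H](C)C(=O)N1[C@@H](Cc2ccccc2)COC1=O | intermediate
21 | (2S,3R)-3,5-bis(TBS-oxy)-2-methylpentanoic acid (fragment A) | CC(C)(C)[Si](C)(C)OCC[C@@H](O[Si](C)(C)C(C)(C)C)[C@H](C)C(=O)O | intermediate
22 | prop-2-yn-1-ol | OCC#C | starting material
23 | (Z)-alkenylmagnesium alkoxide from 22 | Br[Mg]OC/C(C)=C\[Mg]Br | intermediate (not isolated)
24 | (Z)-3-iodo-2-methylprop-2-en-1-ol | OC/C(C)=C\I | intermediate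
25 | (3-bromoprop-1-yn-1-yl)trimethylsilane | C[Si](C)(C)C#CCBr | starting material
26 | [3-(trimethylsilyl)prop-2-yn-1-yl]zinc bromide | C[Si](C)(C)C#CC[Zn]Br | intermediate (not isolated)
27 | (Z)-2-methyl-6-(trimethylsilyl)hex-2-en-5-yn-1-ol | OC/C(C)=C\CC#C[Si](C)(C)C | intermediate
28 | [(Z)-6-bromo-5-methylhex-4-en-1-yn-1-yl]trimethylsilane | BrC/C(C)=C\CC#C[Si](C)(C)C | intermediate
29 | trimethyl[(Z)-5-methyloct-4-ene-1,7-diyn-1-yl]silane | C#CC/C(C)=C\CC#C[Si](C)(C)C | intermediate
30 | trimethyl[(4Z,7E)-5-methyl-8-(Bpin)octa-4,7-dien-1-yn-1-yl]silane | CC1(C)OB(/C=C/C/C(C)=C\CC#C[Si](C)(C)C)OC1(C)C | intermediate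
31 | 4,4,5,5-tetramethyl-2-[(1E,4Z)-4-methylocta-1,4-dien-7-yn-1-yl]-1,3,2-dioxaborolane (fragment B) | CC1(C)OB(/C=C/C/C(C)=C\CC#C)OC1(C)C | intermediate
32 | mixed anhydride of 21 and 2,4,6-trichlorobenzoic acid | CC(C)(C)[Si](C)(C)OCC[C@@H](O[Si](C)(C)C(C)(C)C)[C@H](C)C(=O)OC(=O)c1c(Cl)cc(Cl)cc1Cl | intermediate (not isolated)
33 | (2R,3Z,5Z,7S,8E)-9-iodo-7-methylnona-3,5,8-trien-2-yl (2S,3R)-3,5-bis(TBS-oxy)-2-methylpentanoate | CC(C)(C)[Si](C)(C)OCC[C@@H](O[Si](C)(C)C(C)(C)C)[C@H](C)C(=O)O[C@H](C)/C=C\C=C/[C@H](C)/C=C/I | intermediate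
34 | (2R,3Z,5Z,7S,8E)-9-iodo-7-methylnona-3,5,8-trien-2-yl (2S,3R)-3-(TBS-oxy)-5-hydroxy-2-methylpentanoate | OCC[C@@H](O[Si](C)(C)C(C)(C)C)[C@H](C)C(=O)O[C@H](C)/C=C\C=C/[C@H](C)/C=C/I | intermediate
35 | (2R,3Z,5Z,7S,8E)-9-iodo-7-methylnona-3,5,8-trien-2-yl (2S,3R)-3-(TBS-oxy)-2-methyl-5-oxopentanoate | O=CC[C@@H](O[Si](C)(C)C(C)(C)C)[C@H](C)C(=O)O[C@H](C)/C=C\C=C/[C@H](C)/C=C/I | intermediate
36 | (E)-alkenylzirconocene chloride from 31 | CC1(C)OB(/C=C/C/C(C)=C\C/C=C/[Zr](Cl)(C2C=CC=C2)C2C=CC=C2)OC1(C)C | intermediate (not isolated)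
37 | (E)-alkenyl(methyl)zinc from 31 | CC1(C)OB(/C=C/C/C(C)=C\C/C=C/[Zn]C)OC1(C)C | intermediate (not isolated)
38 | (2R,3Z,5Z,7S,8E)-9-iodo-7-methylnona-3,5,8-trien-2-yl (2S,3R,6E,9Z,12E)-3-(TBS-oxy)-5-hydroxy-2,10-dimethyl-13-(Bpin)trideca-6,9,12-trienoate, both C5 epimers | CC1(C)OB(/C=C/C/C(C)=C\C/C=C/C(O)C[C@@H](O[Si](C)(C)C(C)(C)C)[C@H](C)C(=O)O[C@H](C)/C=C\C=C/[C@H](C)/C=C/I)OC1(C)C | intermediate
39 | 22-membered lactone: 21-olide of (2S,3R,6E,9Z,12E,14E,17Z,19Z)-3-(TBS-oxy)-5,21-dihydroxy-2,10,16-trimethyldocosa-6,9,12,14,17,19-hexaenoic acid, C16 and C21 as in 15, both C5 epimers | C[C@@H]1/C=C\C=C/[C@H](C)/C=C/C=C/C/C(C)=C\C/C=C/C(O)C[C@@H](O[Si](C)(C)C(C)(C)C)[C@H](C)C(=O)O1 | intermediate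
40 | macrocyclic enone: 5-oxo analogue of 39 | C[C@@H]1/C=C\C=C/[C@H](C)/C=C/C=C/C/C(C)=C\C/C=C/C(=O)C[C@@H](O[Si](C)(C)C(C)(C)C)[C@H](C)C(=O)O1 | intermediate (not isolated)
41 | tricyclic keto lactone: ring system and ring stereocentres of the target, C5 ketone, (3R)-TBS-oxy | CC1=CC[C@@H]2[C@H]3C(=O)C[C@@H](O[Si](C)(C)C(C)(C)C)[C@H](C)C(=O)O[C@H](C)/C=C\C=C/[C@H](C)[C@H]3C=C[C@H]2C1 | intermediate
42 | tricyclic (3R)-3-hydroxy-5-keto lactone | CC1=CC[C@@H]2[C@H]3C(=O)C[C@@H](O)[C@H](C)C(=O)O[C@H](C)/C=C\C=C/[C@H](C)[C@H]3C=C[C@H]2C1 | intermediate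
43 | CNP0360406.1 | CC1=CC[C@@H]2[C@H]3/C(O)=C\C(=O)[C@H](C)C(=O)O[C@H](C)/C=C\C=C/[C@H](C)[C@H]3C=C[C@H]2C1 | target

**Step count and risks**

Total step count: 28. Longest linear sequence: 17 steps (steps 1–6, 9–11 and 21–28, from 1).

Most likely to fail:

1. Step 26. The cycloaddition may discriminate poorly between the two faces of the diene, because the A(1,3) bias of an E-alkene is small and the ring has to supply the rest. Some exo cyclization to the cis-fused ring system may also occur, and a slow cycloaddition would give the skipped enone time to isomerize into conjugation. Fallback: a chelation-organized cycloaddition at the free β-hydroxy enone, which sets out from 39 and comes back at 42. HF·pyridine would remove the silyl ether of 39 to give the macrocyclic 3,5-diol F1. MnO2 in CH2Cl2 would oxidize only the allylic C5 carbinol to the macrocyclic β-hydroxy enone F2, which would be treated without isolation with Et2AlCl at −78 to −20 °C. The aluminium alkoxide at C3 and the C5 carbonyl would form a six-membered chelate that holds the dienophile in one conformation next to the C3 stereocentre, raises the endo preference and allows the cycloaddition well below room temperature. The adduct is 42 itself, so step 27 is not needed.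

2. Step 25. Oligomerization by intermolecular coupling, protodeboronation of the alkenylboronate and base-induced migration of the skipped double bonds may compete with ring closure. Fallback: ring closure by a Nozaki–Hiyama–Kishi reaction at C5–C6 after the diene has been made intermolecularly; it sets out from 15, 31 and 21 and comes back at 39. Suzuki–Miyaura coupling of 15 with 31 (Pd(PPh3)4, TlOEt, THF/H2O) would give the pentaenynol (3Z,5Z,8E,10E,13Z)-7,13-dimethylheptadeca-3,5,8,10,13-pentaen-16-yn-2-ol F3. Yamaguchi esterification with 21 would give the bis-silyl ester F4. Hydrozirconation of the terminal alkyne with Cp2Zr(H)Cl and iodinolysis with N-iodosuccinimide would give the (E)-alkenyl iodide F5. Removal of the primary silyl ether with HF·pyridine would give the primary alcohol F6, and Dess–Martin oxidation the aldehyde F7. CrCl2 with catalytic NiCl2 in DMSO/THF at high dilution would then add the alkenyl iodide to the aldehyde and close the 22-membered ring as 39.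

3. Step 24. Competing hydrozirconation of the alkenylboronate or of the skipped diene, β-elimination of the silyloxy group from the aldehyde, or methyl transfer from zinc may erode the coupling. Fallback: a two-stage alkyne route that sets out from 31 and 35 and comes back at 38. Addition of the terminal alkyne of 31 to 35 mediated by Zn(OTf)2 and Et3N would give the propargylic alcohol F8. Ruthenium-catalysed trans-hydrosilylation ([Cp*Ru(MeCN)3]PF6, (EtO)3SiH, CH2Cl2) would give the (Z)-alkenyl(triethoxy)silane F9 with silicon on the carbon remote from the hydroxyl group. Protodesilylation with AgF in aqueous THF/MeOH would then give the (E)-allylic alcohol 38.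

**Further compounds**

F1 | step 26 | macrocyclic 3,5-diol: 21-olide of (2S,3R,6E,9Z,12E,14E,17Z,19Z)-3,5,21-trihydroxy-2,10,16-trimethyldocosa-6,9,12,14,17,19-hexaenoic acid | C[C@@H]1/C=C\C=C/[C@H](C)/C=C/C=C/C/C(C)=C\C/C=C/C(O)C[C@@H](O)[C@H](C)C(=O)O1
F2 | step 26 | macrocyclic β-hydroxy enone: 5-oxo analogue of F1 | C[C@@H]1/C=C\C=C/[C@H](C)/C=C/C=C/C/C(C)=C\C/C=C/C(=O)C[C@@H](O)[C@H](C)C(=O)O1
F3 | step 25 | (3Z,5Z,8E,10E,13Z)-7,13-dimethylheptadeca-3,5,8,10,13-pentaen-16-yn-2-ol, stereocentres as in 15 | O[C@H](C)/C=C\C=C/[C@H](C)/C=C/C=C/C/C(C)=C\CC#C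
F4 | step 25 | ester of F3 with (2S,3R)-3,5-bis(TBS-oxy)-2-methylpentanoic acid | CC(C)(C)[Si](C)(C)OCC[C@@H](O[Si](C)(C)C(C)(C)C)[C@H](C)C(=O)O[C@H](C)/C=C\C=C/[C@H](C)/C=C/C=C/C/C(C)=C\CC#C
F5 | step 25 | (E)-alkenyl iodide from F4 (CH=CHI in place of the terminal alkyne) | CC(C)(C)[Si](C)(C)OCC[C@@H](O[Si](C)(C)C(C)(C)C)[C@H](C)C(=O)O[C@H](C)/C=C\C=C/[C@H](C)/C=C/C=C/C/C(C)=C\C/C=C/I
F6 | step 25 | primary alcohol from F5 | OCC[C@@H](O[Si](C)(C)C(C)(C)C)[C@H](C)C(=O)O[C@H](C)/C=C\C=C/[C@H](C)/C=C/C=C/C/C(C)=C\C/C=C/I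
F7 | step 25 | aldehyde from F6 | O=CC[C@@H](O[Si](C)(C)C(C)(C)C)[C@H](C)C(=O)O[C@H](C)/C=C\C=C/[C@H](C)/C=C/C=C/C/C(C)=C\C/C=C/I
F8 | step 24 | propargylic alcohol from 31 and 35 (both C5 epimers) | CC1(C)OB(/C=C/C/C(C)=C\CC#CC(O)C[C@@H](O[Si](C)(C)C(C)(C)C)[C@H](C)C(=O)O[C@H](C)/C=C\C=C/[C@H](C)/C=C/I)OC1(C)C
F9 | step 24 | (Z)-alkenyl(triethoxy)silane from F8 | CC1(C)OB(/C=C/C/C(C)=C\C/C([Si](OCC)(OCC)OCC)=C/C(O)C[C@@H](O[Si](C)(C)C(C)(C)C)[C@H](C)C(=O)O[C@H](C)/C=C\C=C/[C@H](C)/C=C/I)OC1(C)C
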